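The target is cut at the C8–O4' aryl ether that lies beside the C7 benzylic carbinol of ring A. Because ring B is substituted at C1', C3' and C5', its phenoxy radical can bond only through O4'. A peroxidase-driven cross-coupling joins it to C8 of a free p-hydroxycinnamyl alcohol, and water then adds at C7 of the ring A quinone methide, so the full skeleton arises in one flask without protecting groups. The precursor pair is the unprotected E-cinnamyl alcohol of ring A and the ring B phenol already carrying its (S)-2,3-dihydroxypropyl chain. C7 is afterwards rewritten by oxidation and catalyst-controlled reduction; the 8R series leaves as the erythro diastereomer.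

Key step: step 5

Remark on the chemistry: C7, C8, C9 are the ring A side chain (C1, C2, C3 of the propane-1,3-diol) and primed locants belong to ring B; by CIP analysis the target is (7S,8S,8'S), the threo series. C8 of the C7 ketone is assumed to hold its configuration during the final reduction, so the route does not count on a dynamic reduction and only the 8S half of the ketone can become the target.

Step 1
Reactants: 1 sinapaldehyde, (E)-3-(4-hydroxy-3,5-dimethoxyphenyl)prop-2-enal
Product: 2 sinapyl alcohol, 4-[(E)-3-hydroxyprop-1-en-1-yl]-2,6-dimethoxyphenol
Conditions: NaBH4 (1.5 equiv), EtOAc/MeOH, 0 °C to rt; aq NH4Cl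
Reagents that add atoms: none
Why: Borohydride 1,2-reduction of the cinnamaldehyde carbonyl is faster than conjugate reduction, leaves the E-alkene and the free phenol untouched and forms no stereocentre, so the sensitive monolignol can be made fresh just before the coupling.

Step 2
Reactants: 3 4-bromo-2,6-dimethoxyphenol
Product: 4 2-(benzyloxy)-5-bromo-1,3-dimethoxybenzene
Conditions: BnBr (1.1 equiv), K2CO3 (1.5 equiv), DMF, 60 °C
Reagents that add atoms: benzyl bromide, BrCc1ccccc1
Why: Williamson ether synthesis on the phenoxide masks the acidic OH for the Grignard chemistry with a benzyl group that later leaves by hydrogenolysis together with the side-chain benzyl ether.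

Step 3
Reactants: 4 2-(benzyloxy)-5-bromo-1,3-dimethoxybenzene; 5 (S)-benzyl glycidyl ether, (2S)-2-[(benzyloxy)methyl]oxirane
Product: 7 (2S)-1-(benzyloxy)-3-[4-(benzyloxy)-3,5-dimethoxyphenyl]propan-2-ol, via arylmagnesium bromide 6 (not isolated)
Conditions: Mg turnings, I2 (cat.), THF, reflux; then CuI (10 mol%), 5 (0.8 equiv), THF, −30 to 0 °C; aqueous quench
Reagents that add atoms: none
Why: Copper-catalysed Grignard opening of a terminal epoxide is an SN2 attack at the unsubstituted CH2, so no bond to the stereocentre is broken and C8' is taken over from 5 with its configuration intact (the descriptor stays S because CH2OBn outranks ArCH2 just as it outranked the ring CH2).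

Step 4
Reactants: 7 (2S)-1-(benzyloxy)-3-[4-(benzyloxy)-3,5-dimethoxyphenyl]propan-2-ol
Product: 8 (2S)-3-(4-hydroxy-3,5-dimethoxyphenyl)propane-1,2-diol
Conditions: H2 (1 atm), Pd/C (10%), EtOH, rt
Reagents that add atoms: none
Why: Palladium-catalysed hydrogenolysis cleaves the aryl benzyl ether and the alkyl benzyl ether in one operation, whereas the non-benzylic C8' carbinol and the electron-rich ring are inert, so the ring B phenol is obtained with its (S)-diol unchanged.

Step 5
Reactants: 2 sinapyl alcohol; 8 (2S)-3-(4-hydroxy-3,5-dimethoxyphenyl)propane-1,2-diol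
Product: 10 1-(4-hydroxy-3,5-dimethoxyphenyl)-2-{4-[(2S)-2,3-dihydroxypropyl]-2,6-dimethoxyphenoxy}propane-1,3-diol as the mixture of its four C7/C8 isomers, via quinone methide 9 (not isolated)
Conditions: horseradish peroxidase, H2O2 (1.1 equiv), 8 (3 equiv), acetone/citrate–phosphate buffer pH 5 (1:5), rt, dark; 2 and H2O2 added by syringe pump over 12 h, then 12 h
Reagents that add atoms: water, O
Why: The peroxidase, turned over by H2O2, takes one electron and one proton from each phenol; the radical of 2 has spin density at C8, while the radical of 8 carries methoxy groups at C3' and C5' and the alkyl chain at C1' and so can only bond through O4', and the radical–radical combination gives the C8–O4' ether and quinone methide 9 on ring A. Water from the buffer then adds to C7 of 9 and restores the ring A phenol, which completes the arylglycerol β-aryl ether in the same flask. The closest known reaction type is the peroxidase or Ag2O dehydrogenative cross-coupling of monolignols with phenols that is used to make β-ether lignin model dimers by slow addition (Zutropf mode). No ring is closed. C8 is created in the radical combination and C7 in the water addition, neither under any control, so 10 should form as all four C7/C8 isomers (the erythro pair is expected to prevail for a syringyl quinone methide) with C8' untouched, and both centres are dealt with in steps 6 and 7. The step needs cross-coupling over the β–β self-coupling of 2 and O- over C-coupling on ring B: the first is served by adding 2 slowly to an excess of 8, whose own radical has no productive self-coupling site and can be recovered, the second by the substitution pattern of ring B.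

Step 6
Reactants: 10 1-(4-hydroxy-3,5-dimethoxyphenyl)-2-{4-[(2S)-2,3-dihydroxypropyl]-2,6-dimethoxyphenoxy}propane-1,3-diol (isomer mixture)
Product: 11 3-hydroxy-1-(4-hydroxy-3,5-dimethoxyphenyl)-2-{4-[(2S)-2,3-dihydroxypropyl]-2,6-dimethoxyphenoxy}propan-1-one as both C8 epimers
Conditions: DDQ (1.1 equiv), 1,4-dioxane/THF, rt
Reagents that add atoms: none
Why: DDQ dehydrogenation of a p-hydroxybenzylic alcohol, the reaction used to oxidise phenolic lignin β-ether models at the benzylic carbon, proceeds by phenol-assisted hydride loss from C7 and therefore erases only that stereocentre, while the primary and homobenzylic hydroxyls, C8 and C8' are not touched.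

Step 7
Reactants: 11 3-hydroxy-1-(4-hydroxy-3,5-dimethoxyphenyl)-2-{4-[(2S)-2,3-dihydroxypropyl]-2,6-dimethoxyphenoxy}propan-1-one (both C8 epimers)
Product: 12 (1S,2S)-1-(4-hydroxy-3,5-dimethoxyphenyl)-2-{4-[(2S)-2,3-dihydroxypropyl]-2,6-dimethoxyphenoxy}propane-1,3-diol
Conditions: RuCl(p-cymene)[(R,R)-TsDPEN] (2 mol%), HCO2Na (5 equiv), H2O/MeOH (1:1), pH 6–7 (HCO2H), 40 °C; chromatography removes the (7S,8R) erythro isomer
Reagents that add atoms: none
Why: Noyori–Ikariya asymmetric transfer hydrogenation: the (R,R)-TsDPEN ruthenium hydride adds H to the Re face of the aryl ketone through its CH/π-organised six-membered transition state, which sets C7 as S under catalyst control in both C8 epimers (the sense that gives (R)-1-phenylethanol, renamed S here because the C8 branch outranks the aryl group), so the 8S epimer should give the (7S,8S) threo target and the 8R epimer the (7S,8R) erythro isomer, which is removed as an ordinary diastereomer; C8 and C8' are not changed.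

Compound list
1 | sinapaldehyde, (E)-3-(4-hydroxy-3,5-dimethoxyphenyl)prop-2-enal | COc1cc(/C=C/C=O)cc(OC)c1O | starting material
2 | sinapyl alcohol, 4-[(E)-3-hydroxyprop-1-en-1-yl]-2,6-dimethoxyphenol | COc1cc(/C=C/CO)cc(OC)c1O | intermediate
3 | 4-bromo-2,6-dimethoxyphenol | COc1cc(Br)cc(OC)c1O | starting material
4 | 2-(benzyloxy)-5-bromo-1,3-dimethoxybenzene | COc1cc(Br)cc(OC)c1OCc1ccccc1 | intermediate
5 | (S)-benzyl glycidyl ether, (2S)-2-[(benzyloxy)methyl]oxirane | C1[C@H](O1)COCc1ccccc1 | starting material
6 | [4-(benzyloxy)-3,5-dimethoxyphenyl]magnesium bromide | COc1cc([Mg]Br)cc(OC)c1OCc1ccccc1 | intermediate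
7 | (2S)-1-(benzyloxy)-3-[4-(benzyloxy)-3,5-dimethoxyphenyl]propan-2-ol | COc1cc(C[C@H](O)COCc2ccccc2)cc(OC)c1OCc1ccccc1 | intermediate
8 | (2S)-3-(4-hydroxy-3,5-dimethoxyphenyl)propane-1,2-diol | COc1cc(C[C@H](O)CO)cc(OC)c1O | intermediate
9 | ring A quinone methide, 4-[2-{4-[(2S)-2,3-dihydroxypropyl]-2,6-dimethoxyphenoxy}-3-hydroxypropylidene]-2,6-dimethoxycyclohexa-2,5-dien-1-one | O=C1C(OC)=CC(=CC(CO)Oc2c(OC)cc(C[C@H](O)CO)cc2OC)C=C1OC | intermediate
10 | 1-(4-hydroxy-3,5-dimethoxyphenyl)-2-{4-[(2S)-2,3-dihydroxypropyl]-2,6-dimethoxyphenoxy}propane-1,3-diol, four C7/C8 isomers, C8' S | COc1cc(C(O)C(CO)Oc2c(OC)cc(C[C@H](O)CO)cc2OC)cc(OC)c1O | intermediate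
11 | 3-hydroxy-1-(4-hydroxy-3,5-dimethoxyphenyl)-2-{4-[(2S)-2,3-dihydroxypropyl]-2,6-dimethoxyphenoxy}propan-1-one, both C8 epimers, C8' S | COc1cc(C(=O)C(CO)Oc2c(OC)cc(C[C@H](O)CO)cc2OC)cc(OC)c1O | intermediate
12 | (1S,2S)-1-(4-hydroxy-3,5-dimethoxyphenyl)-2-{4-[(2S)-2,3-dihydroxypropyl]-2,6-dimethoxyphenoxy}propane-1,3-diol, (7S,8S,8'S) | COc1cc([C@H](O)[C@H](CO)Oc2c(OC)cc(C[C@H](O)CO)cc2OC)cc(OC)c1O | target

Total step count: 7. Longest linear sequence: 6 steps (steps 2 to 7, from 3); the other branch is step 1.

Steps most likely to fail

Step 5. The radicals of 2 may combine with each other (β–β self-coupling) faster than they meet the ring B radical. The phenolic product may also be oxidised again and grow into oligomers, and the enzyme may turn over the hindered dimethoxyphenols only slowly. A change of oxidant to Ag2O or laccase/O2 is the first adjustment. The fallback proper forms the C8–O4' bond by ionic chemistry; it sets out from 8 and comes back to the route at 11: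
- Commercial acetosyringone is benzylated (BnBr, K2CO3, DMF) to O-benzylacetosyringone F1.
- F1 is brominated (pyridinium tribromide, THF, rt) to the α-bromo ketone F2.
- The phenoxide of 8 (K2CO3, acetone, rt; the aliphatic hydroxyls are not deprotonated) displaces the bromide to give the aryloxy ketone F3.
- Aldol hydroxymethylation (aqueous CH2O, K2CO3, EtOH/dioxane, rt) installs C9 and should give the benzyl-protected β-hydroxy ketone F4 as both C8 epimers.
- Hydrogenolysis (H2, Pd/C, EtOAc/MeOH, rt, stopped after one equivalent) frees the ring A phenol and delivers 11, which continues with step 7.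

Step 7. Double stereodifferentiation may make the 8S ketone the slow, mismatched partner of the (R,R) catalyst, with eroded facial selectivity at C7. The electron-rich, partly ionised ketone may also be reduced sluggishly, and the threo and erythro products may co-elute. The fallback moves stereocontrol from the metal catalyst to an enzyme pocket that reads C8 as well as the carbonyl face; it sets out from 11 and comes back at 12. An NADPH-dependent ketoreductase is chosen from a commercial panel (NADP+, glucose, glucose dehydrogenase, phosphate buffer pH 7, DMSO co-solvent, 30 °C) for reduction of the 8S ketone only, on its Re face. The unreacted 8R ketone is removed by chromatography. No new compound is made (F0).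

Step 6. Oxidation may not stop at C7: hydride loss at the electron-rich ring B benzylic CH2 or oxidative coupling of the free phenol would consume the unprotected polyol. The fallback gives up the redox relay and resolves the isomers physically; it sets out from 10 and comes back at 12. Compound 10 is split on silica or reversed phase into the erythro pair and the threo pair. The threo pair, (7S,8S,8'S) and (7R,8R,8'S), is then resolved by preparative HPLC on a polysaccharide chiral stationary phase to give 12 directly. The erythro fraction can be returned to a threo/erythro mixture by brief treatment with dilute aqueous acid, which is expected to ionise the syringyl benzylic position reversibly, and recycled. No new compound is made (F0).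

Further compounds
F1 | step 5 | O-benzylacetosyringone, 1-[4-(benzyloxy)-3,5-dimethoxyphenyl]ethanone | COc1cc(C(C)=O)cc(OC)c1OCc1ccccc1
F2 | step 5 | α-bromo ketone, 2-bromo-1-[4-(benzyloxy)-3,5-dimethoxyphenyl]ethanone | COc1cc(C(=O)CBr)cc(OC)c1OCc1ccccc1
F3 | step 5 | aryloxy ketone, 1-[4-(benzyloxy)-3,5-dimethoxyphenyl]-2-{4-[(2S)-2,3-dihydroxypropyl]-2,6-dimethoxyphenoxy}ethanone | COc1cc(C(=O)COc2c(OC)cc(C[C@H](O)CO)cc2OC)cc(OC)c1OCc1ccccc1
F4 | step 5 | benzyl-protected β-hydroxy ketone, 1-[4-(benzyloxy)-3,5-dimethoxyphenyl]-3-hydroxy-2-{4-[(2S)-2,3-dihydroxypropyl]-2,6-dimethoxyphenoxy}propan-1-one, both C8 epimers | COc1cc(C(=O)C(CO)Oc2c(OC)cc(C[C@H](O)CO)cc2OC)cc(OC)c1OCc1ccccc1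
F0 | step 7 | none | none
F0 | step 6 | none | none
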